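**Retrosynthetic overview**

1. The target is a (2S)-flavanone in which ring C is the only ring to be built. Removal of the methoxymethyl (MOM) ethers, oxidation at C4 and exchange of a C4 methoxy group for hydroxyl lead back to a 4-methoxyflavan.
2. Ring C is cut across O1–C2 and C3–C4. The O1–C8a–C4a–C4 unit is an oxygenated ortho-quinone methide of ring A, with C4 carrying OMe, and C2–C3 is the vinyl group of a 2,4,6-trioxygenated styrene (ring B). The strategy rests on this oxadiene and electron-rich alkene pair.
3. The quinone methide comes from a salicylaldehyde, made by ortho-formylation of 4-lavandulyl-3,5-bis(MOM)phenol. Its aryl–CH2 bond is made by Negishi coupling of an aryl iodide (from phloroglucinol by lithiation between the two MOM ethers) with (S)-lavandulylzinc iodide.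
4. C2'' is set by an Evans deconjugative α-prenylation of a senecioyl imide. The styrene comes from 2,4,6-trihydroxybenzaldehyde by MOM protection and Wittig methylenation.
5. Ring order: rings A and B are bought as arenes; ring C is closed in the key cycloaddition, three steps before the end.

Key step: step 13

Remark on the chemistry: which antipode of the imidodiphosphoric acid leads to (2S) cannot be predicted. Both antipodes are available from (R)- or (S)-BINOL, and the one that gives (2S) is taken.

**Route**

Step 1
Reactants: 1 (S)-4-benzyl-2-oxazolidinone; 2 3-methylbut-2-enoyl chloride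
Product: 3 (S)-4-benzyl-3-(3-methylbut-2-enoyl)oxazolidin-2-one
Conditions: n-BuLi, THF, −78 °C; then 2, −78 → 0 °C
Reagents that add atoms: none
Why: N-acylation of the lithiated oxazolidinone by the acid chloride is standard imide formation and creates no stereocenter.

Step 2
Reactants: 3 (S)-4-benzyl-3-(3-methylbut-2-enoyl)oxazolidin-2-one; 4 prenyl bromide (1-bromo-3-methylbut-2-ene)
Product: 6 (S)-4-benzyl-3-[(2S)-5-methyl-2-(prop-1-en-2-yl)hex-4-enoyl]oxazolidin-2-one, via sodium dienolate 5 (not isolated)
Conditions: NaN(SiMe3)2, THF, −78 °C; then 4, −78 → −40 °C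
Reagents that add atoms: none
Why: γ-deprotonation gives the chelated (Z)-dienolate, which in an Evans deconjugative alkylation reacts at the α-carbon on the face opposite the benzyl group, setting the (S) centre that becomes C2'' and leaving the double bond as the isopropenyl group.

Step 3
Reactants: 6 (S)-4-benzyl-3-[(2S)-5-methyl-2-(prop-1-en-2-yl)hex-4-enoyl]oxazolidin-2-one
Product: 7 (S)-lavandulol, (2S)-5-methyl-2-(prop-1-en-2-yl)hex-4-en-1-ol
Conditions: LiBH4, H2O (1 equiv), Et2O, 0 °C
Reagents that add atoms: none
Why: reductive cleavage of the imide by LiBH4 gives the primary alcohol and releases the auxiliary under conditions too mild to epimerise or reconjugate the β,γ-unsaturated centre.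

Step 4
Reactants: 7 (S)-lavandulol
Product: 8 (S)-lavandulyl iodide, (3S)-3-(iodomethyl)-2,6-dimethylhepta-1,5-diene
Conditions: PPh3, I2, imidazole, CH2Cl2, 0 °C
Reagents that add atoms: iodine, [I][I]
Why: the Appel-type iodination substitutes the primary CH2–O carbon by SN2 and leaves the adjacent stereocenter untouched.

Step 5
Reactants: 9 phloroglucinol
Product: 10 3,5-bis(methoxymethoxy)phenol
Conditions: MOMCl (2 equiv), i-Pr2NEt, CH2Cl2/DMF, 0 °C → rt
Reagents that add atoms: chloromethyl methyl ether, COCCl
Why: O-alkylation of two of the three equivalent phenols is a statistical Williamson-type protection, and the bis-ether should be separable from the mono- and tris-ethers, which can be recycled.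

Step 6
Reactants: 10 3,5-bis(methoxymethoxy)phenol
Product: 11 [3,5-bis(methoxymethoxy)phenoxy]triisopropylsilane
Conditions: TIPSCl, imidazole, DMF, rt
Reagents that add atoms: triisopropylsilyl chloride, CC(C)[Si](Cl)(C(C)C)C(C)C
Why: silylation of the last phenol installs an orthogonal, bulky and poorly coordinating group that should stay out of the directed metalation.

Step 7
Reactants: 11 [3,5-bis(methoxymethoxy)phenoxy]triisopropylsilane
Product: 13 [4-iodo-3,5-bis(methoxymethoxy)phenoxy]triisopropylsilane, via aryllithium 12 (not isolated)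
Conditions: n-BuLi, THF, 0 °C; then I2, −78 °C
Reagents that add atoms: iodine, [I][I]
Why: directed ortho-metalation should take place at the C–H flanked by the two coordinating MOM ethers rather than next to the bulky silyl ether, and iodine traps the aryllithium.

Step 8
Reactants: 13 [4-iodo-3,5-bis(methoxymethoxy)phenoxy]triisopropylsilane; 8 (S)-lavandulyl iodide
Product: 15 {3,5-bis(methoxymethoxy)-4-[(2R)-5-methyl-2-(prop-1-en-2-yl)hex-4-en-1-yl]phenoxy}triisopropylsilane, via lavandulylzinc iodide 14 (not isolated)
Conditions: 8, Zn dust, LiCl, THF, 40 °C; then 13, Pd(OAc)2 (cat.), SPhos (cat.), THF, 50 °C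
Reagents that add atoms: none
Why: in this Negishi sp3–sp2 coupling the non-basic primary alkylzinc should couple without the E2 elimination that threatens direct alkylation of an aryllithium by this β-branched iodide, and the stereocenter β to zinc takes no part (the descriptor changes from S to R only through the priority rules).

Step 9
Reactants: 15 {3,5-bis(methoxymethoxy)-4-[(2R)-5-methyl-2-(prop-1-en-2-yl)hex-4-en-1-yl]phenoxy}triisopropylsilane
Product: 16 3,5-bis(methoxymethoxy)-4-[(2R)-5-methyl-2-(prop-1-en-2-yl)hex-4-en-1-yl]phenol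
Conditions: Bu4NF, THF, 0 °C; aq. NH4Cl
Reagents that add atoms: none
Why: fluoride cleaves the aryl silyl ether selectively, while the MOM ethers and the alkenes are inert.

Step 10
Reactants: 16 3,5-bis(methoxymethoxy)-4-[(2R)-5-methyl-2-(prop-1-en-2-yl)hex-4-en-1-yl]phenol
Product: 17 6-hydroxy-2,4-bis(methoxymethoxy)-3-[(2R)-5-methyl-2-(prop-1-en-2-yl)hex-4-en-1-yl]benzaldehyde
Conditions: MgCl2, Et3N, (CH2O)n, MeCN, reflux
Reagents that add atoms: paraformaldehyde (as formaldehyde), C=O
Why: in the Casnati–Skattebøl ortho-formylation the magnesium phenoxide delivers formaldehyde only ortho to the one free hydroxyl, a second formaldehyde oxidises the benzylic alkoxide, and the two ortho positions are equivalent, so one salicylaldehyde should form.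

Step 11
Reactants: 18 2,4,6-trihydroxybenzaldehyde
Product: 19 2,4,6-tris(methoxymethoxy)benzaldehyde
Conditions: NaH, MOMCl, DMF/THF, 0 °C → rt
Reagents that add atoms: chloromethyl methyl ether, COCCl
Why: exhaustive O-alkylation of the three phenoxides is a standard protection, the strong base being needed for the chelated ortho hydroxyls.

Step 12
Reactants: 19 2,4,6-tris(methoxymethoxy)benzaldehyde
Product: 20 2,4,6-tris(methoxymethoxy)styrene
Conditions: Ph3PCH3Br, KOt-Bu, THF, 0 °C → rt
Reagents that add atoms: methyltriphenylphosphonium bromide, C[P+](c1ccccc1)(c1ccccc1)c1ccccc1.[Br-]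
Why: Wittig methylenation of a non-enolisable aromatic aldehyde is reliable even with two ortho substituents.

Step 13
Reactants: 17 6-hydroxy-2,4-bis(methoxymethoxy)-3-[(2R)-5-methyl-2-(prop-1-en-2-yl)hex-4-en-1-yl]benzaldehyde; 20 2,4,6-tris(methoxymethoxy)styrene; 21 trimethyl orthoformate
Product: 24 (2S)-4-methoxy-5,7-bis(methoxymethoxy)-6-[(2R)-5-methyl-2-(prop-1-en-2-yl)hex-4-en-1-yl]-2-[2,4,6-tris(methoxymethoxy)phenyl]chromane (mixture of C4 epimers), via dimethyl acetal 22 (not isolated), via 4-methoxy ortho-quinone methide 23 (not isolated)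
Conditions: HC(OMe)3 (3 equiv), C2-symmetric imidodiphosphoric acid from 3,3'-bis(2,4,6-triethylphenyl)-BINOL (5–10 mol%), 5 Å MS, CH2Cl2/cyclohexane, −40 → −20 °C
Reagents that add atoms: none
Why: Proposed new method: HC(OMe)3 and the acid convert aldehyde 17 into acetal 22, which loses methanol to the 4-methoxy ortho-quinone methide 23 (an oxocarbenium–phenol ion pair with the chiral imidodiphosphate); the nucleophilic CH2 of styrene 20 adds to the methide carbon (C3–C4 bond) and the quinoid oxygen then captures the C2 benzylic cation stabilised by the three ring B oxygens (O1–C2 bond). The closest known reactions are chiral phosphoric and imidodiphosphoric acid catalysed [4+2] cycloadditions of ortho-quinone methides with styrenes, the intramolecular variant that starts from salicylaldehydes and alcohols, and the racemic acid-promoted union of salicylaldehyde acetals with styrenes to 4-alkoxyflavans; the enantioselective intermolecular acetal version on a polyoxygenated pair is not established. Ring C closes in an inverse-electron-demand hetero-Diels–Alder [4+2] mode that is asynchronous or stepwise (C–C bond first, then closure of the six-membered oxygen ring). C2 is set by the confined chiral counter-anion, which must shield one face of the methide–styrene assembly; the distant lavandulyl centre is a spectator and C4 forms as a mixture that the later oxidation erases. Regiochemistry follows from polarity (styrene CH2 to the electrophilic methide carbon), and the 6-lavandulyl pattern follows from the aldehyde lying ortho to the only free phenol, which is para to the side chain. Chemoselectivity over the MOM ethers and the lavandulyl alkenes rests on the far easier ionisation of the trioxygenated benzylic acetal, and low temperature with a moderately acidic catalyst is needed so that re-ionisation at C2–O1 does not erode the selectivity.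

Step 14
Reactants: 24 (2S)-4-methoxyflavan (C4 epimers)
Product: 25 (2S)-5,7-bis(methoxymethoxy)-6-[(2R)-5-methyl-2-(prop-1-en-2-yl)hex-4-en-1-yl]-2-[2,4,6-tris(methoxymethoxy)phenyl]chroman-4-ol (mixture of C4 epimers)
Conditions: HCl (0.05 M), THF/H2O (2:1), 0 °C → rt, dilute
Reagents that add atoms: water, O
Why: this SN1 solvolysis should be selective because the C4 cation is flanked by three ring A oxygens held coplanar by the ring fusion and so forms far more readily than cations from the MOM ethers or from C2–O1, and excess water captures it.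

Step 15
Reactants: 25 (2S)-flavan-4-ol (C4 epimers)
Product: 26 (2S)-5,7-bis(methoxymethoxy)-6-[(2R)-5-methyl-2-(prop-1-en-2-yl)hex-4-en-1-yl]-2-[2,4,6-tris(methoxymethoxy)phenyl]chroman-4-one
Conditions: Dess–Martin periodinane, pyridine, CH2Cl2, 0 °C → rt
Reagents that add atoms: none
Why: Dess–Martin oxidation of the secondary benzylic alcohol under buffered conditions converges both C4 epimers on the ketone without touching the alkenes, the MOM ethers or C2.

Step 16
Reactants: 26 penta-MOM flavanone
Product: 27 (2S)-5,7-dihydroxy-6-[(2R)-5-methyl-2-(prop-1-en-2-yl)hex-4-en-1-yl]-2-(2,4,6-trihydroxyphenyl)chroman-4-one (CNP0107340.3)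
Conditions: HCl (ca. 1 M in MeOH), 0 °C → rt
Reagents that add atoms: none
Why: acid-catalysed transacetalisation moves the five MOM groups to methanol as dimethoxymethane, and because O1 is now part of a vinylogous ester and therefore less basic, C2–O1 ionisation should be slow enough at room temperature to keep C2.

**Compound list**

1 | (S)-4-benzyl-2-oxazolidinone | O=C1N[C@@H](Cc2ccccc2)CO1 | starting material
2 | 3-methylbut-2-enoyl chloride | CC(C)=CC(=O)Cl | starting material
3 | (S)-4-benzyl-3-(3-methylbut-2-enoyl)oxazolidin-2-one | CC(C)=CC(=O)N1[C@@H](Cc2ccccc2)COC1=O | intermediate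
4 | prenyl bromide | CC(C)=CCBr | starting material
5 | sodium (Z)-dienolate of 3 (not isolated) | C=C(C)/C=C(\[O-])N1[C@@H](Cc2ccccc2)COC1=O.[Na+] | intermediate
6 | (S)-4-benzyl-3-[(2S)-5-methyl-2-(prop-1-en-2-yl)hex-4-enoyl]oxazolidin-2-one | O=C([C@@H](CC=C(C)C)C(C)=C)N1[C@@H](Cc2ccccc2)COC1=O | intermediate
7 | (S)-lavandulol | OC[C@@H](CC=C(C)C)C(C)=C | intermediate
8 | (S)-lavandulyl iodide | IC[C@@H](CC=C(C)C)C(C)=C | intermediate
9 | phloroglucinol | Oc1cc(O)cc(O)c1 | starting material
10 | 3,5-bis(methoxymethoxy)phenol | COCOc1cc(O)cc(OCOC)c1 | intermediate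
11 | [3,5-bis(methoxymethoxy)phenoxy]triisopropylsilane | COCOc1cc(O[Si](C(C)C)(C(C)C)C(C)C)cc(OCOC)c1 | intermediate
12 | 2,6-bis(methoxymethoxy)-4-(triisopropylsilyloxy)phenyllithium (not isolated) | [Li]c1c(OCOC)cc(O[Si](C(C)C)(C(C)C)C(C)C)cc1OCOC | intermediate
13 | [4-iodo-3,5-bis(methoxymethoxy)phenoxy]triisopropylsilane | COCOc1cc(O[Si](C(C)C)(C(C)C)C(C)C)cc(OCOC)c1I | intermediate
14 | (S)-lavandulylzinc iodide (not isolated) | I[Zn]C[C@@H](CC=C(C)C)C(C)=C | intermediate
15 | {3,5-bis(methoxymethoxy)-4-[(2R)-5-methyl-2-(prop-1-en-2-yl)hex-4-en-1-yl]phenoxy}triisopropylsilane | COCOc1cc(O[Si](C(C)C)(C(C)C)C(C)C)cc(OCOC)c1C[C@@H](CC=C(C)C)C(C)=C | intermediate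
16 | 3,5-bis(methoxymethoxy)-4-[(2R)-5-methyl-2-(prop-1-en-2-yl)hex-4-en-1-yl]phenol | COCOc1cc(O)cc(OCOC)c1C[C@@H](CC=C(C)C)C(C)=C | intermediate
17 | 6-hydroxy-2,4-bis(methoxymethoxy)-3-[(2R)-5-methyl-2-(prop-1-en-2-yl)hex-4-en-1-yl]benzaldehyde | O=Cc1c(O)cc(OCOC)c(C[C@@H](CC=C(C)C)C(C)=C)c1OCOC | intermediate
18 | 2,4,6-trihydroxybenzaldehyde | O=Cc1c(O)cc(O)cc1O | starting material
19 | 2,4,6-tris(methoxymethoxy)benzaldehyde | COCOc1cc(OCOC)c(C=O)c(OCOC)c1 | intermediate
20 | 2,4,6-tris(methoxymethoxy)styrene | C=Cc1c(OCOC)cc(OCOC)cc1OCOC | intermediate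
21 | trimethyl orthoformate | COC(OC)OC | starting material
22 | dimethyl acetal of 17 (not isolated) | COC(OC)c1c(O)cc(OCOC)c(C[C@@H](CC=C(C)C)C(C)=C)c1OCOC | intermediate
23 | 4-methoxy ortho-quinone methide (not isolated) | COC=C1C(=O)C=C(OCOC)C(C[C@@H](CC=C(C)C)C(C)=C)=C1OCOC | intermediate
24 | (2S)-4-methoxy-5,7-bis(methoxymethoxy)-6-[(2R)-lavandulyl]-2-[2,4,6-tris(methoxymethoxy)phenyl]chromane, C4 epimers | COC1C[C@@H](c2c(OCOC)cc(OCOC)cc2OCOC)Oc2cc(OCOC)c(C[C@@H](CC=C(C)C)C(C)=C)c(OCOC)c12 | intermediate
25 | (2S)-5,7-bis(methoxymethoxy)-6-[(2R)-lavandulyl]-2-[2,4,6-tris(methoxymethoxy)phenyl]chroman-4-ol, C4 epimers | OC1C[C@@H](c2c(OCOC)cc(OCOC)cc2OCOC)Oc2cc(OCOC)c(C[C@@H](CC=C(C)C)C(C)=C)c(OCOC)c12 | intermediate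
26 | (2S)-5,7-bis(methoxymethoxy)-6-[(2R)-lavandulyl]-2-[2,4,6-tris(methoxymethoxy)phenyl]chroman-4-one | O=C1C[C@@H](c2c(OCOC)cc(OCOC)cc2OCOC)Oc2cc(OCOC)c(C[C@@H](CC=C(C)C)C(C)=C)c(OCOC)c12 | intermediate
27 | (2S)-5,7-dihydroxy-6-[(2R)-5-methyl-2-(prop-1-en-2-yl)hex-4-en-1-yl]-2-(2,4,6-trihydroxyphenyl)chroman-4-one | C=C(C)[C@H](CC=C(C)C)Cc1c(O)cc2c(c1O)C(=O)C[C@@H](c1c(O)cc(O)cc1O)O2 | target

**Step count**

Total step count: 16.
Longest linear sequence: 11 steps (steps 1, 2, 3, 4, 8, 9, 10, 13, 14, 15, 16).

**Steps most likely to fail**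

Step 13. The counter-anion may give poor facial control at C2. The selectivity may also erode through reversible ionisation of the C2–O1 bond, and the acid may cleave MOM ethers or oligomerise the styrene. The fallback uses known chemistry. It sets out from 17, 20 and 21, which are combined with an achiral acid (p-TsOH cat., CH2Cl2, −20 °C) in the established acid-promoted union of salicylaldehyde acetals with styrenes; this should give the 4-methoxyflavan as a mixture of C2 epimers F1. The conditions of steps 14 and 15 should then lead through the C2-epimeric flavan-4-ol F2 to the C2-epimeric penta-MOM flavanone F3. Kinetic resolution by Noyori asymmetric transfer hydrogenation with RuCl[(R,R)-TsDPEN](p-cymene) and HCO2H/Et3N should reduce the (2R) epimer to the cis-(2R,4R)-flavan-4-ol F4 and leave the (2S) ketone untouched. That ketone is 26, where the route resumes; F4 should be removable by chromatography.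

Step 14. The C4 cation may lose a proton to give the flav-3-ene or alkylate C8 of a second molecule. The acid may also hydrolyse MOM ethers or epimerise C2 through C2–O1 ionisation. The fallback replaces solvolysis and alcohol oxidation by a single oxidative step that needs no acid. It sets out from 24: DDQ in CH2Cl2/pH 7 buffer at 0 °C should abstract hydride from the α-methoxy benzylic C4–H, and water should collapse the resulting oxocarbenium ion to the ketone and methanol. It returns to the route at 26, bypasses 25 and makes no new compound (F0). It is held in reserve and not used first, because hydride abstraction at C1'' or C2 could compete.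

Step 16. Protic acid may epimerise C2 through ring opening towards the chalcone. It may also add the freed C5 and C7 hydroxyls, or methanol, across the lavandulyl double bonds. The fallback removes the MOM groups without protic acid. It sets out from 26: TMSOTf and 2,2'-bipyridyl in CH2Cl2 at 0 °C should convert the aryl MOM ethers into the penta(trimethylsilyl) ether F5, and brief treatment with water in THF should hydrolyse the silyl ethers. It returns to the route at 27.

**Further compounds**

F1 | step 13 | 4-methoxy-5,7-bis(methoxymethoxy)-6-[(2R)-lavandulyl]-2-[2,4,6-tris(methoxymethoxy)phenyl]chromane, mixture of C2 and C4 epimers | COC1CC(c2c(OCOC)cc(OCOC)cc2OCOC)Oc2cc(OCOC)c(C[C@@H](CC=C(C)C)C(C)=C)c(OCOC)c12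
F2 | step 13 | 5,7-bis(methoxymethoxy)-6-[(2R)-lavandulyl]-2-[2,4,6-tris(methoxymethoxy)phenyl]chroman-4-ol, mixture of C2 and C4 epimers | OC1CC(c2c(OCOC)cc(OCOC)cc2OCOC)Oc2cc(OCOC)c(C[C@@H](CC=C(C)C)C(C)=C)c(OCOC)c12
F3 | step 13 | 5,7-bis(methoxymethoxy)-6-[(2R)-lavandulyl]-2-[2,4,6-tris(methoxymethoxy)phenyl]chroman-4-one, mixture of C2 epimers | O=C1CC(c2c(OCOC)cc(OCOC)cc2OCOC)Oc2cc(OCOC)c(C[C@@H](CC=C(C)C)C(C)=C)c(OCOC)c12
F4 | step 13 | (2R,4R)-5,7-bis(methoxymethoxy)-6-[(2R)-lavandulyl]-2-[2,4,6-tris(methoxymethoxy)phenyl]chroman-4-ol | O[C@@H]1C[C@H](c2c(OCOC)cc(OCOC)cc2OCOC)Oc2cc(OCOC)c(C[C@@H](CC=C(C)C)C(C)=C)c(OCOC)c12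
F0 | step 14 | none | none
F5 | step 16 | (2S)-6-[(2R)-lavandulyl]-5,7-bis(trimethylsilyloxy)-2-[2,4,6-tris(trimethylsilyloxy)phenyl]chroman-4-one | O=C1C[C@@H](c2c(O[Si](C)(C)C)cc(O[Si](C)(C)C)cc2O[Si](C)(C)C)Oc2cc(O[Si](C)(C)C)c(C[C@@H](CC=C(C)C)C(C)=C)c(O[Si](C)(C)C)c12
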